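**Retrosynthetic overview**

1. The target is a trans-(3R,4R)-3,4-dibenzyl-γ-butyrolactone. Rings A (3,4-dimethoxyphenyl) and B (3-hydroxy-4,5-dimethoxyphenyl) are bought, so the lactone (O1–C2–C3–C4–C5) is the only ring formed in the route.
2. Last disconnections: the O-benzyl ether on ring B (hydrogenolysis) and the C3–CH2(ring B) bond (trans-selective enolate alkylation of the (R)-4-(3,4-dimethoxybenzyl) lactone with a ring B benzylic bromide).
3. The lactone is closed at C3–C4 by a catalytic enantioselective intramolecular carbenoid C–H insertion of the achiral, acyclic 3-(3,4-dimethoxyphenyl)propyl diazoacetate. This one step makes the ring, the C–C bond and the C4 stereocentre, and C4 then directs C3.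
4. Enabling feature: C4 is the methine β to the ring oxygen O1 and C3 is α to the C2 carbonyl. Opened at C3–C4, C3 can carry a diazo group, and C4 is a prochiral CH2 held 1,5 to it through the ester; it is neither deactivated by oxygen (as C5 is) nor beyond five-ring reach (as the benzylic CH2 is).
5. Precursors: the diazo ester comes from 3-(3,4-dimethoxyphenyl)propan-1-ol and bromoacetyl bromide; the ring B bromide comes from 3-hydroxy-4,5-dimethoxybenzaldehyde.

Key step: step 3

Assumption: Rh2(4R-MPPIM)4 is taken to be the catalyst antipode that gives the (R)-lactone, by analogy with the sense of induction of this catalyst family with alkyl diazoacetates; both antipodes are equally accessible (from either enantiomer of asparagine), so the mirror-image catalyst would be used without other change if the sense were the reverse.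

**Route**

Step 1
Reactants: 1 3-(3,4-dimethoxyphenyl)propan-1-ol; 2 bromoacetyl bromide
Product: 3 3-(3,4-dimethoxyphenyl)propyl bromoacetate
Conditions: NaHCO3, MeCN, 0 °C
Reagents that add atoms: none
Why: Acylation of a primary alcohol by an acid bromide (nucleophilic acyl substitution) with NaHCO3 as acid scavenger should be clean; no stereocentre is involved.

Step 2
Reactants: 3 3-(3,4-dimethoxyphenyl)propyl bromoacetate
Product: 5 3-(3,4-dimethoxyphenyl)propyl diazoacetate, via N-alkylated ditosylhydrazine 4 (not isolated)
Conditions: TsNHNHTs, DBU, THF, 0 °C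
Reagents that add atoms: N,N'-ditosylhydrazine Cc1ccc(cc1)S(=O)(=O)NNS(=O)(=O)c1ccc(C)cc1
Why: SN2 N-alkylation of the sulfonyl hydrazide anion by the α-bromo ester, followed by base-induced double elimination of sulfinate (Bamford–Stevens-type), is a standard mild conversion of bromoacetates into diazoacetates; no stereocentre is involved.

Step 3
Reactants: 5 3-(3,4-dimethoxyphenyl)propyl diazoacetate
Product: 6 (R)-4-(3,4-dimethoxybenzyl)dihydrofuran-2(3H)-one
Conditions: Rh2(4R-MPPIM)4 [dirhodium tetrakis(methyl (4R)-2-oxo-1-(3-phenylpropanoyl)imidazolidine-4-carboxylate)] (1 mol%), CH2Cl2, reflux, slow addition of 5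
Reagents that add atoms: none
Why: The divalent rhodium carboxamidate decomposes the diazo ester with loss of N2 to an electrophilic rhodium carbenoid at C3, which inserts through a concerted, asynchronous three-centre transition state into one C–H bond of the methylene β to the ester oxygen, forming the C3–C4 bond as the hydrogen passes to C3. The closest known reaction type is the enantioselective intramolecular C–H insertion of alkyl diazoacetates catalysed by chiral dirhodium carboxamidates, which is established for 3-arylpropyl diazoacetates as a route to 4-benzyl-γ-butyrolactones. The lactone closes in the five-membered (1,5-insertion) mode, with the ester O–C(=O) unit inside the forming ring. The C4 stereocentre is set by the catalyst alone: the (4R)-imidazolidinone ligands orient the bound carbenoid so that only one of the two enantiotopic C–H bonds of the prochiral methylene can reach it, which should give the (R)-lactone in high enantiomeric excess. The step needs site selectivity and the substrate secures it: the O–CH2 hydrogens are inductively deactivated and would lead to a strained β-lactone, the benzylic hydrogens would need a six-membered closure, and the electron-rich ring A lies too far along the chain for aromatic cycloaddition to compete with five-ring closure of the mild carboxamidate carbenoid. Slow addition of 5 keeps the carbenoid from dimerising to maleate and fumarate esters.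

Step 4
Reactants: 7 3-hydroxy-4,5-dimethoxybenzaldehyde
Product: 8 3-(benzyloxy)-4,5-dimethoxybenzaldehyde
Conditions: BnBr, K2CO3, DMF, rt
Reagents that add atoms: benzyl bromide BrCc1ccccc1
Why: Williamson ether synthesis on the phenoxide masks the only acidic OH of ring B as a benzyl ether, which should survive hydride, PBr3 and enolate chemistry and is removable by hydrogenolysis at the end.

Step 5
Reactants: 8 3-(benzyloxy)-4,5-dimethoxybenzaldehyde
Product: 9 [3-(benzyloxy)-4,5-dimethoxyphenyl]methanol
Conditions: NaBH4, MeOH, 0 °C
Reagents that add atoms: none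
Why: Chemoselective hydride reduction of the aryl aldehyde to the benzylic alcohol; the ethers are inert and no stereocentre is formed.

Step 6
Reactants: 9 [3-(benzyloxy)-4,5-dimethoxyphenyl]methanol
Product: 10 1-(benzyloxy)-5-(bromomethyl)-2,3-dimethoxybenzene
Conditions: PBr3, CH2Cl2, 0 °C
Reagents that add atoms: phosphorus tribromide BrP(Br)Br
Why: The benzylic alcohol is converted into the bromide through its phosphite ester (SN2 displacement by bromide) at 0 °C, mild and brief enough to leave the benzyl and methyl ethers intact; the bromide is used without storage.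

Step 7
Reactants: 6 (R)-4-(3,4-dimethoxybenzyl)dihydrofuran-2(3H)-one; 10 1-(benzyloxy)-5-(bromomethyl)-2,3-dimethoxybenzene
Product: 12 (3R,4R)-3-[3-(benzyloxy)-4,5-dimethoxybenzyl]-4-(3,4-dimethoxybenzyl)dihydrofuran-2(3H)-one, via lithium enolate 11 (not isolated)
Conditions: LiN(SiMe3)2, THF, −78 °C; then 10, DMPU, −78 to −20 °C
Reagents that add atoms: none
Why: Kinetic deprotonation gives the lithium enolate, which is C-alkylated (SN2) by the benzylic bromide on the ring face anti to the C4 benzyl group, so C3 is set trans to C4 (3R) under substrate control, as is general for α-alkylation of 4-substituted γ-butyrolactone enolates; C4 is not enolisable and keeps its configuration.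

Step 8
Reactants: 12 (3R,4R)-3-[3-(benzyloxy)-4,5-dimethoxybenzyl]-4-(3,4-dimethoxybenzyl)dihydrofuran-2(3H)-one
Product: 13 (3R,4R)-4-(3,4-dimethoxybenzyl)-3-(3-hydroxy-4,5-dimethoxybenzyl)dihydrofuran-2(3H)-one
Conditions: H2 (1 atm), 10% Pd/C, EtOAc, rt
Reagents that add atoms: none
Why: Hydrogenolysis of the aryl benzyl ether over Pd/C under neutral conditions should free the ring B phenol without touching the lactone, the methyl ethers or either stereocentre, since no base is present to epimerise C3.

**Compound list**

1 | 3-(3,4-dimethoxyphenyl)propan-1-ol | COc1ccc(CCCO)cc1OC | starting material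
2 | bromoacetyl bromide | BrCC(Br)=O | starting material
3 | 3-(3,4-dimethoxyphenyl)propyl bromoacetate | COc1ccc(CCCOC(=O)CBr)cc1OC | intermediate
4 | 3-(3,4-dimethoxyphenyl)propyl 2-[1,2-bis(4-methylbenzenesulfonyl)hydrazin-1-yl]acetate (not isolated) | COc1ccc(CCCOC(=O)CN(NS(=O)(=O)c2ccc(C)cc2)S(=O)(=O)c2ccc(C)cc2)cc1OC | intermediate
5 | 3-(3,4-dimethoxyphenyl)propyl diazoacetate | COc1ccc(CCCOC(=O)C=[N+]=[N-])cc1OC | intermediate
6 | (R)-4-(3,4-dimethoxybenzyl)dihydrofuran-2(3H)-one | COc1ccc(C[C@H]2COC(=O)C2)cc1OC | intermediate
7 | 3-hydroxy-4,5-dimethoxybenzaldehyde | COc1cc(C=O)cc(O)c1OC | starting material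
8 | 3-(benzyloxy)-4,5-dimethoxybenzaldehyde | COc1cc(C=O)cc(OCc2ccccc2)c1OC | intermediate
9 | [3-(benzyloxy)-4,5-dimethoxyphenyl]methanol | COc1cc(CO)cc(OCc2ccccc2)c1OC | intermediate
10 | 1-(benzyloxy)-5-(bromomethyl)-2,3-dimethoxybenzene (3-benzyloxy-4,5-dimethoxybenzyl bromide) | COc1cc(CBr)cc(OCc2ccccc2)c1OC | intermediate
11 | lithium (R)-4-(3,4-dimethoxybenzyl)-4,5-dihydrofuran-2-olate (not isolated) | COc1ccc(C[C@H]2COC([O-])=C2)cc1OC.[Li+] | intermediate
12 | (3R,4R)-3-[3-(benzyloxy)-4,5-dimethoxybenzyl]-4-(3,4-dimethoxybenzyl)dihydrofuran-2(3H)-one | COc1ccc(C[C@H]2COC(=O)[C@@H]2Cc2cc(OCc3ccccc3)c(OC)c(OC)c2)cc1OC | intermediate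
13 | (3R,4R)-4-(3,4-dimethoxybenzyl)-3-(3-hydroxy-4,5-dimethoxybenzyl)dihydrofuran-2(3H)-one | COc1ccc(C[C@H]2COC(=O)[C@@H]2Cc2cc(O)c(OC)c(OC)c2)cc1OC | target

**Step count**

Total steps: 8. Longest linear sequence: 5 steps (steps 1, 2, 3, 7, 8; the ring B branch, steps 4, 5, 6, 7, 8, is equally long).

**Steps most likely to fail, with fallbacks**

Step 3. The enantiotopic C–H discrimination or the site selectivity may erode (insertion next to oxygen, attack on the electron-rich ring A), or the carbenoid may dimerise. The fallback sets C4 with an oxazolidinone auxiliary and closes the lactone by C–O bond formation; it sets out from 1 and returns at 6. Alcohol 1 would be oxidised (TEMPO, PhI(OAc)2, MeCN/H2O) to 3-(3,4-dimethoxyphenyl)propanoic acid F1. This is coupled through its pivaloyl mixed anhydride (PivCl, Et3N, LiCl, THF) with (S)-4-benzyloxazolidin-2-one to give (S)-4-benzyl-3-[3-(3,4-dimethoxyphenyl)propanoyl]oxazolidin-2-one F2. Its sodium Z-enolate (NaN(SiMe3)2, THF, −78 °C) should be alkylated by tert-butyl bromoacetate on the face away from the auxiliary benzyl group to give tert-butyl (R)-3-[(S)-4-benzyl-2-oxooxazolidine-3-carbonyl]-4-(3,4-dimethoxyphenyl)butanoate F3. Reductive removal of the auxiliary (LiBH4, THF/MeOH, 0 °C) gives tert-butyl (R)-4-(3,4-dimethoxyphenyl)-3-(hydroxymethyl)butanoate F4, and CF3CO2H in CH2Cl2 closes it to lactone 6.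

Step 7. Facial selectivity may be incomplete, a second alkylation may occur, or the labile electron-rich benzylic bromide may be lost by ionisation and self-alkylation before the enolate captures it. The fallback replaces alkylation by an aldol addition and hydrogenolysis; it sets out from 6 (with aldehyde 8 in place of bromide 10) and returns at 13. The lithium enolate of 6 (LiN(SiMe3)2, THF, −78 °C) is added to aldehyde 8, anti to the C4 substituent, to give (3S,4R)-3-{[3-(benzyloxy)-4,5-dimethoxyphenyl](hydroxy)methyl}-4-(3,4-dimethoxybenzyl)dihydrofuran-2(3H)-one F5 as a mixture of carbinol epimers, which is of no consequence. Hydrogenolysis (H2, 10% Pd/C, AcOH, catalytic HClO4) should then cleave both the benzylic C–OH bond and the O-benzyl ether to give 13 directly.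

Step 2. Sulfinate elimination may be incomplete, or the diazo ester may decompose under adventitious acid during isolation. The fallback builds the diazo group by diazo transfer and deacylation; it sets out from 1 and returns at 5. Alcohol 1 is acetoacetylated with 2,2,6-trimethyl-4H-1,3-dioxin-4-one (xylene, 140 °C) to give 3-(3,4-dimethoxyphenyl)propyl 3-oxobutanoate F6. Diazo transfer (MsN3, Et3N, MeCN) gives 3-(3,4-dimethoxyphenyl)propyl 2-diazo-3-oxobutanoate F7, and deacetylation with LiOH in THF/H2O gives diazoacetate 5.

**Further compounds**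

F1 | step 3 | 3-(3,4-dimethoxyphenyl)propanoic acid | COc1ccc(CCC(=O)O)cc1OC
F2 | step 3 | (S)-4-benzyl-3-[3-(3,4-dimethoxyphenyl)propanoyl]oxazolidin-2-one | COc1ccc(CCC(=O)N2[C@@H](Cc3ccccc3)COC2=O)cc1OC
F3 | step 3 | tert-butyl (R)-3-[(S)-4-benzyl-2-oxooxazolidine-3-carbonyl]-4-(3,4-dimethoxyphenyl)butanoate | COc1ccc(C[C@H](CC(=O)OC(C)(C)C)C(=O)N2[C@@H](Cc3ccccc3)COC2=O)cc1OC
F4 | step 3 | tert-butyl (R)-4-(3,4-dimethoxyphenyl)-3-(hydroxymethyl)butanoate | COc1ccc(C[C@H](CC(=O)OC(C)(C)C)CO)cc1OC
F5 | step 7 | (3S,4R)-3-{[3-(benzyloxy)-4,5-dimethoxyphenyl](hydroxy)methyl}-4-(3,4-dimethoxybenzyl)dihydrofuran-2(3H)-one, mixture of carbinol epimers | COc1ccc(C[C@H]2COC(=O)[C@@H]2C(O)c2cc(OCc3ccccc3)c(OC)c(OC)c2)cc1OC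
F6 | step 2 | 3-(3,4-dimethoxyphenyl)propyl 3-oxobutanoate | COc1ccc(CCCOC(=O)CC(C)=O)cc1OC
F7 | step 2 | 3-(3,4-dimethoxyphenyl)propyl 2-diazo-3-oxobutanoate | COc1ccc(CCCOC(=O)C(=[N+]=[N-])C(C)=O)cc1OC
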